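## Retrosynthetic overview
1. Agastenol ⇒ fluoride desilylation and Steglich esterification ⇒ O-silyl 4-hydroxybenzoic acid + (2R,3S,4E)-2-aryl-4-benzylidene-3-(hydroxymethyl)oxolane.
2. Oxolane ⇒ C5–O bond by SN2 cyclodehydration of a 1,4-diol, made by DIBAL-H reduction of an (E)-α-benzylidene-γ-lactone. The C2–O bond is never broken.
3. (E)-Benzylidene ⇒ lactone enolate aldol with O-TIPS-vanillin, then E1cB dehydration.
4. trans-β,γ-Disubstituted lactone ⇒ ketoreductase-catalysed dynamic reductive kinetic resolution of a stereolabile 2-aroylsuccinate, which sets both stereocentres ⇒ vanillin, Meldrum's acid, allyl alcohol, methyl bromoacetate.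
5. Ring order: γ-butyrolactone first (step 5), opened in step 11, oxolane closed in step 12.

Assumption: the SMILES is read as (2R,3S,4E), 2,3-trans, and a ketoreductase variant with the stated selectivity is picked from a commercial screening panel.
Abbreviation: Ar = 3-methoxy-4-(triisopropylsilyloxy)phenyl.

## Route

Step 1
Reactants: 1 vanillin (4-hydroxy-3-methoxybenzaldehyde)
Product: 2 3-methoxy-4-(triisopropylsilyloxy)benzaldehyde
Conditions: TIPSCl (1.1 equiv), imidazole (2 equiv), DMF, 0 °C to rt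
Reagents that add atoms: triisopropylsilyl chloride CC(C)[Si](Cl)(C(C)C)C(C)C
Why: Imidazole-promoted O-silylation of the only OH gives a bulky aryl TIPS ether that survives the later bases, hydrides and mild acids and falls to fluoride at the end.

Step 2
Reactants: 2 3-methoxy-4-(triisopropylsilyloxy)benzaldehyde
Product: 3 3-methoxy-4-(triisopropylsilyloxy)benzoic acid
Conditions: NaClO2, NaH2PO4, 2-methyl-2-butene, t-BuOH/THF/H2O, 0 °C to rt
Reagents that add atoms: sodium chlorite [Na+].[O-]Cl=O
Why: The Pinnick oxidation takes ArCHO to ArCO2H at about pH 4, where the aryl silyl ether is stable, and the alkene scavenger prevents chlorination of the electron-rich ring.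

Step 3
Reactants: 3 3-methoxy-4-(triisopropylsilyloxy)benzoic acid; 4 Meldrum's acid (2,2-dimethyl-1,3-dioxane-4,6-dione); 5 allyl alcohol
Product: 7 allyl 3-Ar-3-oxopropanoate, via acyl Meldrum's acid 6 (not isolated)
Conditions: DCC (1.1 equiv), DMAP (1.5 equiv), CH2Cl2, 0 °C to rt; filter, KHSO4 wash; then 5 (3 equiv), toluene, 95 °C
Reagents that add atoms: none
Why: In this Oikawa–Yonemitsu β-keto ester synthesis, carbodiimide C-acylation of Meldrum's acid is followed by thermal loss of acetone and CO2 in the presence of allyl alcohol, which gives the allyl β-keto ester cleanly.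

Step 4
Reactants: 7 allyl 3-Ar-3-oxopropanoate; 8 methyl bromoacetate
Product: 10 1-allyl 4-methyl 2-(Ar-carbonyl)butanedioate (racemic, α-centre configurationally labile), via sodium enolate 9 (not isolated)
Conditions: NaH (1.05 equiv), THF, 0 °C; then 8 (1.0 equiv), 0 °C to rt
Reagents that add atoms: sodium hydride [Na+].[H-] (sodium kept only in intermediate 9)
Why: SN2 C-alkylation of the stabilised β-keto ester enolate with one equivalent of a reactive α-bromo ester stops at mono-alkylation, and the new α-carbon equilibrates through the enol, so no configuration is fixed yet.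

Step 5
Reactants: 10 1-allyl 4-methyl 2-(Ar-carbonyl)butanedioate
Product: 12 allyl (2R,3R)-2-Ar-5-oxooxolane-3-carboxylate (trans), via hydroxy diester 11 (not isolated)
Conditions: ketoreductase (KRED, NADPH-dependent alcohol dehydrogenase, (R)-selective variant), NADP+ (cat.), i-PrOH (15 vol%), KPi buffer pH 7.0, MgSO4 (1 mM), DMSO (5 vol%), 30 °C; MTBE extraction; then PPTS (10 mol%), toluene, 50 °C
Reagents that add atoms: none
Why: In this enzymatic dynamic reductive kinetic resolution the α-carbon of 10 racemises through its enol at pH 7 while the ketoreductase reduces only the (R)-keto ester by hydride delivery to the Si face of the ketone; this fixes the carbinol (R) and the α-carbon (R) together, and mild acid-catalysed lactonisation onto the methyl ester then gives the trans lactone without touching either centre.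

Step 6
Reactants: 12 allyl (2R,3R)-2-Ar-5-oxooxolane-3-carboxylate
Product: 13 (2R,3R)-2-Ar-5-oxooxolane-3-carboxylic acid
Conditions: Pd(PPh3)4 (3 mol%), N-methylaniline (2 equiv), THF, rt; dilute citric acid wash
Reagents that add atoms: none
Why: Tsuji–Trost-type Pd(0) deallylation with a weakly basic allyl acceptor frees the acid under neutral conditions, so the epimerisable C3 and the acid-labile benzylic lactone C–O bond are both left alone.

Step 7
Reactants: 13 (2R,3R)-2-Ar-5-oxooxolane-3-carboxylic acid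
Product: 14 (4S,5R)-4-(hydroxymethyl)-5-Ar-oxolan-2-one
Conditions: BH3·SMe2 (1.5 equiv), THF, 0 °C to rt; MeOH quench
Reagents that add atoms: none
Why: Borane reduces a free carboxylic acid much faster than a lactone, and after this chemoselective reduction the ring carbon bearing CH2OH can no longer epimerise (the descriptor changes to S only through CIP priorities).

Step 8
Reactants: 14 (4S,5R)-4-(hydroxymethyl)-5-Ar-oxolan-2-one
Product: 15 (4S,5R)-4-[(tert-butyldimethylsilyloxy)methyl]-5-Ar-oxolan-2-one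
Conditions: TBSCl (1.2 equiv), imidazole (2.5 equiv), CH2Cl2, 0 °C
Reagents that add atoms: tert-butyldimethylsilyl chloride CC(C)(C)[Si](C)(C)Cl
Why: Fast silylation of the primary alcohol, done directly on crude 14, blocks translactonisation to the isomeric lactone and marks this oxygen for later selective release.

Step 9
Reactants: 15 (4S,5R)-4-[(tert-butyldimethylsilyloxy)methyl]-5-Ar-oxolan-2-one; 2 3-methoxy-4-(triisopropylsilyloxy)benzaldehyde
Product: 17 (4S,5R)-3-[hydroxy(Ar)methyl]-4-[(tert-butyldimethylsilyloxy)methyl]-5-Ar-oxolan-2-one (mixture of diastereomers at the two new transient centres), via lithium enolate 16 (not isolated)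
Conditions: LDA (commercial solution, 1.1 equiv), THF, −78 °C; then 2 (1.2 equiv), −78 °C; AcOH quench at −78 °C
Reagents that add atoms: lithium diisopropylamide [Li+].CC(C)[N-]C(C)C (lithium kept only in intermediate 16)
Why: This is a lithium enolate aldol addition in which the lactone α-CH2 is the only acidic site, there is no β-leaving group, and both new centres are erased in the next step.

Step 10
Reactants: 17 aldol adducts
Product: 19 (3E,4S,5R)-3-(Ar-methylidene)-4-[(tert-butyldimethylsilyloxy)methyl]-5-Ar-oxolan-2-one, via mesylate 18 (not isolated)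
Conditions: MsCl (1.5 equiv), Et3N (3 equiv), CH2Cl2, 0 °C; then DBU (3 equiv), 0 °C to rt; chromatography
Reagents that add atoms: methanesulfonyl chloride CS(=O)(=O)Cl (atoms kept only in intermediate 18)
Why: Mesylation followed by DBU-induced E1cB elimination funnels all aldol diastereomers through the enolate to the favoured (E)-benzylidene lactone, with the aryl group anti to C=O and cis to C4 as in the target, and any Z isomer is removed on silica.

Step 11
Reactants: 19 (E)-benzylidene lactone
Product: 20 (1R,2S,3E)-1-Ar-3-(Ar-methylidene)-2-[(tert-butyldimethylsilyloxy)methyl]butane-1,4-diol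
Conditions: DIBAL-H (4.5 equiv), CH2Cl2, −78 to −20 °C; Na2SO4·10H2O quench
Reagents that add atoms: none
Why: DIBAL-H reduces the α,β-unsaturated lactone in 1,2-fashion to the allylic alcohol without conjugate reduction, and because the acyl–oxygen bond is the one cleaved, the benzylic C–O configuration and the alkene geometry are kept.

Step 12
Reactants: 20 diol
Product: 21 (2R,3S,4E)-2-Ar-4-(Ar-methylidene)-3-[(tert-butyldimethylsilyloxy)methyl]oxolane
Conditions: PPh3 (1.5 equiv), DIAD (1.5 equiv), toluene, 0 °C to rt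
Reagents that add atoms: none
Why: In this Mitsunobu cyclodehydration the unhindered primary allylic OH is activated and displaced 5-exo-tet by the benzylic OH, so C2 keeps its R configuration; the neutral SN2 conditions avoid an allyl cation (E/Z scrambling, attack at the benzylic terminus) and avoid silyl migration.

Step 13
Reactants: 21 tris-silyl oxolane
Product: 22 [(2R,3S,4E)-2-Ar-4-(Ar-methylidene)oxolan-3-yl]methanol
Conditions: PPTS (0.3 equiv), MeOH/CH2Cl2 (4:1), 35 °C
Reagents that add atoms: none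
Why: In acid-catalysed methanolysis a primary alkyl TBS ether is cleaved far faster than hindered, acid-stable aryl TIPS ethers, and PPTS is too weak to ionise the benzylic or allylic ether bonds.

Step 14
Reactants: 23 4-hydroxybenzoic acid
Product: 25 4-(tert-butyldimethylsilyloxy)benzoic acid, via bis-silyl compound 24 (not isolated)
Conditions: TBSCl (2.4 equiv), imidazole (5 equiv), DMF, rt; then AcOH/THF/H2O (3:1:1), rt
Reagents that add atoms: tert-butyldimethylsilyl chloride CC(C)(C)[Si](C)(C)Cl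
Why: Exhaustive silylation followed by selective hydrolysis of the much more labile silyl ester leaves only the phenol protected.

Step 15
Reactants: 22 primary alcohol; 25 4-(tert-butyldimethylsilyloxy)benzoic acid
Product: 26 [(2R,3S,4E)-2-Ar-4-(Ar-methylidene)oxolan-3-yl]methyl 4-(tert-butyldimethylsilyloxy)benzoate
Conditions: DCC (1.3 equiv), DMAP (0.3 equiv), 25 (1.2 equiv), CH2Cl2, 0 °C to rt
Reagents that add atoms: none
Why: Steglich esterification acylates the only free hydroxyl under near-neutral conditions that disturb neither a stereocentre nor the alkene.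

Step 16
Reactants: 26 tris-silyl agastenol
Product: 27 agastenol, [(2R,3S,4E)-2-(4-hydroxy-3-methoxyphenyl)-4-[(4-hydroxy-3-methoxyphenyl)methylidene]oxolan-3-yl]methyl 4-hydroxybenzoate
Conditions: TBAF (3.5 equiv), AcOH (4 equiv), THF, 0 °C, light excluded
Reagents that add atoms: none
Why: Fluoride cleaves all three aryl silyl ethers, and the AcOH buffer protonates each phenoxide at once, so there is no ester cleavage and no quinone-methide opening of the benzylic ether that could epimerise C2.

## Compound list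
1 | vanillin | COc1cc(C=O)ccc1O | starting material
2 | 3-methoxy-4-(triisopropylsilyloxy)benzaldehyde | COc1cc(C=O)ccc1O[Si](C(C)C)(C(C)C)C(C)C | intermediate
3 | 3-methoxy-4-(triisopropylsilyloxy)benzoic acid | COc1cc(C(=O)O)ccc1O[Si](C(C)C)(C(C)C)C(C)C | intermediate
4 | Meldrum's acid | CC1(C)OC(=O)CC(=O)O1 | starting material
5 | allyl alcohol | C=CCO | starting material
6 | 5-[hydroxy(Ar)methylidene]-2,2-dimethyl-1,3-dioxane-4,6-dione (not isolated) | COc1cc(C(O)=C2C(=O)OC(C)(C)OC2=O)ccc1O[Si](C(C)C)(C(C)C)C(C)C | intermediate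
7 | allyl 3-Ar-3-oxopropanoate | COc1cc(C(=O)CC(=O)OCC=C)ccc1O[Si](C(C)C)(C(C)C)C(C)C | intermediate
8 | methyl bromoacetate | COC(=O)CBr | starting material
9 | sodium enolate of 7 (not isolated) | [Na+].COc1cc(C([O-])=CC(=O)OCC=C)ccc1O[Si](C(C)C)(C(C)C)C(C)C | intermediate
10 | 1-allyl 4-methyl 2-(Ar-carbonyl)butanedioate (racemic, labile α-centre) | COc1cc(C(=O)C(CC(=O)OC)C(=O)OCC=C)ccc1O[Si](C(C)C)(C(C)C)C(C)C | intermediate
11 | 1-allyl 4-methyl (2R)-2-[(R)-hydroxy(Ar)methyl]butanedioate (not isolated) | O[C@@H](c1ccc(O[Si](C(C)C)(C(C)C)C(C)C)c(OC)c1)[C@@H](CC(=O)OC)C(=O)OCC=C | intermediate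
12 | allyl (2R,3R)-2-Ar-5-oxooxolane-3-carboxylate | C1C(=O)O[C@@H](c2ccc(O[Si](C(C)C)(C(C)C)C(C)C)c(OC)c2)[C@@H]1C(=O)OCC=C | intermediate
13 | (2R,3R)-2-Ar-5-oxooxolane-3-carboxylic acid | C1C(=O)O[C@@H](c2ccc(O[Si](C(C)C)(C(C)C)C(C)C)c(OC)c2)[C@@H]1C(=O)O | intermediate
14 | (4S,5R)-4-(hydroxymethyl)-5-Ar-oxolan-2-one | C1C(=O)O[C@@H](c2ccc(O[Si](C(C)C)(C(C)C)C(C)C)c(OC)c2)[C@@H]1CO | intermediate
15 | (4S,5R)-4-[(tert-butyldimethylsilyloxy)methyl]-5-Ar-oxolan-2-one | C1C(=O)O[C@@H](c2ccc(O[Si](C(C)C)(C(C)C)C(C)C)c(OC)c2)[C@@H]1CO[Si](C)(C)C(C)(C)C | intermediate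
16 | lithium enolate of 15 (not isolated) | [Li+].C1=C([O-])O[C@@H](c2ccc(O[Si](C(C)C)(C(C)C)C(C)C)c(OC)c2)[C@@H]1CO[Si](C)(C)C(C)(C)C | intermediate
17 | aldol adducts (two new centres unassigned, mixture) | COc1cc(C(O)C2C(=O)O[C@@H](c3ccc(O[Si](C(C)C)(C(C)C)C(C)C)c(OC)c3)[C@@H]2CO[Si](C)(C)C(C)(C)C)ccc1O[Si](C(C)C)(C(C)C)C(C)C | intermediate
18 | mesylates of 17 (not isolated) | COc1cc(C(OS(C)(=O)=O)C2C(=O)O[C@@H](c3ccc(O[Si](C(C)C)(C(C)C)C(C)C)c(OC)c3)[C@@H]2CO[Si](C)(C)C(C)(C)C)ccc1O[Si](C(C)C)(C(C)C)C(C)C | intermediate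
19 | (3E,4S,5R)-3-(Ar-methylidene)-4-[(tert-butyldimethylsilyloxy)methyl]-5-Ar-oxolan-2-one | COc1cc(/C=C2/C(=O)O[C@@H](c3ccc(O[Si](C(C)C)(C(C)C)C(C)C)c(OC)c3)[C@@H]2CO[Si](C)(C)C(C)(C)C)ccc1O[Si](C(C)C)(C(C)C)C(C)C | intermediate
20 | (1R,2S,3E)-1-Ar-3-(Ar-methylidene)-2-[(tert-butyldimethylsilyloxy)methyl]butane-1,4-diol | O[C@@H](c1ccc(O[Si](C(C)C)(C(C)C)C(C)C)c(OC)c1)[C@@H](/C(CO)=C\c1ccc(O[Si](C(C)C)(C(C)C)C(C)C)c(OC)c1)CO[Si](C)(C)C(C)(C)C | intermediate
21 | (2R,3S,4E)-2-Ar-4-(Ar-methylidene)-3-[(tert-butyldimethylsilyloxy)methyl]oxolane | COc1cc(/C=C2/CO[C@@H](c3ccc(O[Si](C(C)C)(C(C)C)C(C)C)c(OC)c3)[C@@H]2CO[Si](C)(C)C(C)(C)C)ccc1O[Si](C(C)C)(C(C)C)C(C)C | intermediate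
22 | [(2R,3S,4E)-2-Ar-4-(Ar-methylidene)oxolan-3-yl]methanol | COc1cc(/C=C2/CO[C@@H](c3ccc(O[Si](C(C)C)(C(C)C)C(C)C)c(OC)c3)[C@@H]2CO)ccc1O[Si](C(C)C)(C(C)C)C(C)C | intermediate
23 | 4-hydroxybenzoic acid | O=C(O)c1ccc(O)cc1 | starting material
24 | tert-butyldimethylsilyl 4-(tert-butyldimethylsilyloxy)benzoate (not isolated) | CC(C)(C)[Si](C)(C)OC(=O)c1ccc(O[Si](C)(C)C(C)(C)C)cc1 | intermediate
25 | 4-(tert-butyldimethylsilyloxy)benzoic acid | O=C(O)c1ccc(O[Si](C)(C)C(C)(C)C)cc1 | intermediate
26 | tris-silyl agastenol | COc1cc(/C=C2/CO[C@@H](c3ccc(O[Si](C(C)C)(C(C)C)C(C)C)c(OC)c3)[C@@H]2COC(=O)c2ccc(O[Si](C)(C)C(C)(C)C)cc2)ccc1O[Si](C(C)C)(C(C)C)C(C)C | intermediate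
27 | agastenol | COc1cc(/C=C2/CO[C@@H](c3ccc(O)c(OC)c3)[C@@H]2COC(=O)c2ccc(O)cc2)ccc1O | target

## Step count
- Total step count: 16.
- Longest linear sequence: 15 steps (steps 1–13, 15 and 16, from vanillin).

## Steps most likely to fail and their fallbacks

**(i) Step 5.** No ketoreductase may accept the α-branched, doubly bulky ketone, or the diastereoselectivity may be poor. The fallback sets out from 7 and comes back at 12, and it sets the two centres one after the other.
- The unbranched keto ester 7, a classical substrate of this enzyme class, is reduced with an (R)-selective ketoreductase and i-PrOH to allyl (3R)-3-hydroxy-3-Ar-propanoate F1.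
- LDA (2.2 equiv, THF, −78 to −30 °C) converts it into the chelated dilithium alkoxide-enolate F2.
- Methyl bromoacetate 8 (DMPU, −78 to −40 °C) alkylates F2 on the face away from the aryl group (Fráter–Seebach alkylation). This gives the anti isomer 1-allyl 4-methyl (2S)-2-[(R)-hydroxy(Ar)methyl]butanedioate F3.
- PPTS in toluene closes F3 to the cis lactone allyl (2R,3S)-2-Ar-5-oxooxolane-3-carboxylate F4.
- DBU (0.3 equiv, CH2Cl2, rt) epimerises the ester-bearing carbon to the more stable trans isomer, which is 12.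

**(ii) Step 10, together with step 9.** Retro-aldol reaction or an insufficient E/Z ratio in the dehydration could spoil this step. The fallback sets out from 15 and comes back at 19, and it replaces aldol and elimination by a phosphonate olefination.
- Enolate 16 (LDA, THF, −78 °C) is trapped on oxygen with diethyl chlorophosphate to give the ketene acetal phosphate (2R,3S)-2-Ar-3-[(tert-butyldimethylsilyloxy)methyl]-2,3-dihydrofuran-5-yl diethyl phosphate F5.
- Further LDA (2.2 equiv, −78 °C to rt) induces the 1,3-phosphorus O-to-C shift. This gives diethyl [(4S,5R)-5-Ar-4-[(tert-butyldimethylsilyloxy)methyl]-2-oxooxolan-3-yl]phosphonate F6.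
- Horner–Wadsworth–Emmons reaction of F6 with aldehyde 2 under Masamune–Roush conditions (LiCl, DBU, MeCN, rt) gives the (E)-benzylidene lactone 19 directly.

**(iii) Step 12.** Activation of the wrong hydroxyl, or ionisation of the electron-rich allylic system, could cause trouble. The fallback sets out from 19 and comes back at 21, and it bypasses the diol altogether.
- DIBAL-H (1.1 equiv, CH2Cl2, −78 °C) stops at the lactol (3E,4S,5R)-3-(Ar-methylidene)-4-[(tert-butyldimethylsilyloxy)methyl]-5-Ar-oxolan-2-ol F7, a mixture of anomers.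
- Ionic reduction of F7 with Et3SiH and BF3·OEt2 (CH2Cl2, −78 °C) delivers hydride to the carbon next to the ring oxygen of the oxocarbenium ion. This gives 21 with the ring never opened.

## Further compounds
F1 | step 5 | allyl (3R)-3-hydroxy-3-Ar-propanoate | O[C@@H](c1ccc(O[Si](C(C)C)(C(C)C)C(C)C)c(OC)c1)CC(=O)OCC=C
F2 | step 5 | dilithium alkoxide-enolate of F1 | [Li+].[Li+].[O-][C@@H](c1ccc(O[Si](C(C)C)(C(C)C)C(C)C)c(OC)c1)C=C([O-])OCC=C
F3 | step 5 | 1-allyl 4-methyl (2S)-2-[(R)-hydroxy(Ar)methyl]butanedioate | O[C@@H](c1ccc(O[Si](C(C)C)(C(C)C)C(C)C)c(OC)c1)[C@H](CC(=O)OC)C(=O)OCC=C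
F4 | step 5 | allyl (2R,3S)-2-Ar-5-oxooxolane-3-carboxylate (cis) | C1C(=O)O[C@@H](c2ccc(O[Si](C(C)C)(C(C)C)C(C)C)c(OC)c2)[C@H]1C(=O)OCC=C
F5 | step 10 | (2R,3S)-2-Ar-3-[(tert-butyldimethylsilyloxy)methyl]-2,3-dihydrofuran-5-yl diethyl phosphate | C1=C(OP(=O)(OCC)OCC)O[C@@H](c2ccc(O[Si](C(C)C)(C(C)C)C(C)C)c(OC)c2)[C@@H]1CO[Si](C)(C)C(C)(C)C
F6 | step 10 | diethyl [(4S,5R)-5-Ar-4-[(tert-butyldimethylsilyloxy)methyl]-2-oxooxolan-3-yl]phosphonate (epimers at C3) | CCOP(=O)(OCC)C1C(=O)O[C@@H](c2ccc(O[Si](C(C)C)(C(C)C)C(C)C)c(OC)c2)[C@@H]1CO[Si](C)(C)C(C)(C)C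
F7 | step 12 | (3E,4S,5R)-3-(Ar-methylidene)-4-[(tert-butyldimethylsilyloxy)methyl]-5-Ar-oxolan-2-ol (anomers) | COc1cc(/C=C2/C(O)O[C@@H](c3ccc(O[Si](C(C)C)(C(C)C)C(C)C)c(OC)c3)[C@@H]2CO[Si](C)(C)C(C)(C)C)ccc1O[Si](C(C)C)(C(C)C)C(C)C
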